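**Retrosynthetic overview**
- Bisoflavolin L ⇐ four-fold O-demethylation of its tetra-O-methyl ether; the molecule has no stereocentre.
- Both 4H-chromen-4-one rings ⇐ acid cyclisation of a bis(β-keto dimethyl acetal), itself from a two-fold Tl(III) oxidative 1,2-aryl shift of a bis(2'-hydroxychalcone).
- Bis-chalcone ⇐ two successive Claisen–Schmidt aldol condensations (the key C–C bonds) on a diaryl ether dialdehyde with one formyl group masked as a dioxolane: first with 3-chloro-2-hydroxy-4,6-dimethoxyacetophenone, then with paeonol.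
- Diaryl ether ⇐ SNAr of isovanillin ethylene acetal on 4-fluorobenzaldehyde; chloro-acetophenone ⇐ ortho-Fries rearrangement of 2-chloro-3,5-dimethoxyphenyl acetate, which fixes Cl at the future C-8.
- Ring order: the four benzene rings are bought; the two pyranone rings are formed last, together, in step 9.

Assumption: the target is achiral, so "single enantiomer" needs no stereocontrol; 2-chloro-3,5-dimethoxyphenol is taken as a catalogue building block.

**Step 1**
Reactants: 1 2-chloro-3,5-dimethoxyphenol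
Product: 2 2-chloro-3,5-dimethoxyphenyl acetate
Conditions: Ac2O (1.5 equiv), pyridine, DMAP (cat.), CH2Cl2, 0 °C → rt
Reagents that add atoms: acetic anhydride CC(=O)OC(C)=O
Why: DMAP-catalysed O-acylation of a phenol is quantitative and sets up the Fries rearrangement.

**Step 2**
Reactants: 2 2-chloro-3,5-dimethoxyphenyl acetate
Product: 4 1-(3-chloro-2-hydroxy-4,6-dimethoxyphenyl)ethanone, via difluoroboron chelate 3 (not isolated)
Conditions: BF3·OEt2 (3 equiv), 1,2-dichloroethane, 85 °C; then H2O/EtOH, 70 °C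
Reagents that add atoms: none
Why: Lewis-acid Fries rearrangement sends the acetyl group to the only free position ortho to the phenol oxygen, driven by the six-membered BF2 chelate (the para site is flanked by two OMe groups), so Cl ends up between OH and OMe.

**Step 3**
Reactants: 5 isovanillin (3-hydroxy-4-methoxybenzaldehyde)
Product: 6 5-(1,3-dioxolan-2-yl)-2-methoxyphenol
Conditions: ethylene glycol (3 equiv), p-TsOH·H2O (2 mol %), toluene, reflux, Dean–Stark; Et3N quench
Reagents that add atoms: ethylene glycol OCCO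
Why: Acid-catalysed acetalisation with azeotropic water removal masks this aldehyde so the two formyl groups can be condensed one at a time; the phenol is untouched.

**Step 4**
Reactants: 6 5-(1,3-dioxolan-2-yl)-2-methoxyphenol; 7 4-fluorobenzaldehyde
Product: 8 4-[5-(1,3-dioxolan-2-yl)-2-methoxyphenoxy]benzaldehyde
Conditions: K2CO3 (2 equiv), DMF, 110 °C, N2
Reagents that add atoms: none
Why: SNAr (addition–elimination) of the phenoxide on the para-formyl-activated aryl fluoride is a dependable diaryl ether synthesis, and the dioxolane is stable to base.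

**Step 5**
Reactants: 8 4-[5-(1,3-dioxolan-2-yl)-2-methoxyphenoxy]benzaldehyde; 4 1-(3-chloro-2-hydroxy-4,6-dimethoxyphenyl)ethanone
Product: 10 (E)-1-(3-chloro-2-hydroxy-4,6-dimethoxyphenyl)-3-{4-[5-(1,3-dioxolan-2-yl)-2-methoxyphenoxy]phenyl}prop-2-en-1-one, via aldol adduct 9 (not isolated)
Conditions: KOH (50% aq, excess, not consumed in the net equation), EtOH, 0 °C → rt, 48 h; then AcOH to pH 6 at 0 °C
Reagents that add atoms: none
Why: Claisen–Schmidt crossed aldol condensation of the methyl ketone enolate with a non-enolisable aldehyde, followed by E1cB dehydration, gives the (E)-enone, as for other 2'-hydroxy-4',6'-dimethoxychalcones.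

**Step 6**
Reactants: 10 the chalcone acetal from step 5
Product: 11 3-{4-[(E)-3-(3-chloro-2-hydroxy-4,6-dimethoxyphenyl)-3-oxoprop-1-enyl]phenoxy}-4-methoxybenzaldehyde
Conditions: 1 M aq HCl, THF, rt, 2 h
Reagents that add atoms: water O
Why: Acid-catalysed acetal hydrolysis of the electron-rich aryl dioxolane is fast at room temperature, while the hydrogen-bonded 2'-hydroxychalcone does not cyclise under these conditions.

**Step 7**
Reactants: 11 the chalcone aldehyde from step 6; 12 paeonol (1-(2-hydroxy-4-methoxyphenyl)ethanone)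
Product: 14 (E)-1-(3-chloro-2-hydroxy-4,6-dimethoxyphenyl)-3-(4-{5-[(E)-3-(2-hydroxy-4-methoxyphenyl)-3-oxoprop-1-enyl]-2-methoxyphenoxy}phenyl)prop-2-en-1-one, via aldol adduct 13 (not isolated)
Conditions: KOH (50% aq, excess, not consumed in the net equation), EtOH, rt, 48–72 h; then 1 M HCl to pH 4
Reagents that add atoms: none
Why: A second Claisen–Schmidt aldol condensation forms the other (E)-enone; the chalcone already present sits as its phenoxide, a poor Michael acceptor, and does not undergo retro-aldol at room temperature.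

**Step 8**
Reactants: 14 the bis-chalcone from step 7
Product: 15 1-(3-chloro-2-hydroxy-4,6-dimethoxyphenyl)-2-(4-{5-[1-(2-hydroxy-4-methoxyphenyl)-3,3-dimethoxy-1-oxopropan-2-yl]-2-methoxyphenoxy}phenyl)-3,3-dimethoxypropan-1-one (diastereomer mixture)
Conditions: Tl(NO3)3·3H2O (2.4 equiv), MeOH/HC(OMe)3/CH2Cl2, rt, 24 h; filter off TlNO3, aqueous wash, use crude
Reagents that add atoms: methanol CO
Why: Thallium(III) nitrate oxidative rearrangement of 2'-hydroxychalcones (oxythallation, then 1,2-shift of the oxygen-donor-substituted B ring and acetal trapping) happens at both enones; the two new stereocentres are uncontrolled and are destroyed in step 9.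

**Step 9**
Reactants: 15 the bis(β-keto dimethyl acetal) from step 8
Product: 16 8-chloro-5,7-dimethoxy-3-{4-[2-methoxy-5-(7-methoxy-4-oxo-4H-chromen-3-yl)phenoxy]phenyl}-4H-chromen-4-one
Conditions: 10% aq HCl (cat.), MeOH/1,4-dioxane, 65 °C, 3 h
Reagents that add atoms: none
Why: Acid-catalysed intramolecular transacetalisation by each ortho phenol, then loss of methanol, closes both pyranone rings; the hydroxyl next to Cl is the only free one on that ring, so Cl is at C-8.

**Step 10**
Reactants: 16 the tetra-O-methyl bis-isoflavone from step 9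
Product: 17 Bisoflavolin L (8-chloro-5,7-dihydroxy-3-{4-[2-hydroxy-5-(7-hydroxy-4-oxo-4H-chromen-3-yl)phenoxy]phenyl}-4H-chromen-4-one)
Conditions: BBr3 (1 M in CH2Cl2, 12 equiv), CH2Cl2, −78 °C → rt, 24 h (40 °C if needed); then H2O, 0 °C
Reagents that add atoms: none
Why: BBr3 Lewis-acid ether cleavage (bromide SN2 at the O-methyl of each boron–ether adduct) removes all four methyl groups and leaves the diaryl ether, aryl chloride and chromenones intact.

**Compound list**
1 | 2-chloro-3,5-dimethoxyphenol | Oc1cc(OC)cc(OC)c1Cl | starting material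
2 | 2-chloro-3,5-dimethoxyphenyl acetate | CC(=O)Oc1cc(OC)cc(OC)c1Cl | intermediate
3 | O,O-difluoroboron chelate of 1-(3-chloro-2-hydroxy-4,6-dimethoxyphenyl)ethanone | CC1=[O+][B-](F)(F)Oc2c(Cl)c(OC)cc(OC)c12 | intermediate (not isolated)
4 | 1-(3-chloro-2-hydroxy-4,6-dimethoxyphenyl)ethanone | CC(=O)c1c(O)c(Cl)c(OC)cc1OC | intermediate
5 | isovanillin (3-hydroxy-4-methoxybenzaldehyde) | COc1ccc(C=O)cc1O | starting material
6 | 5-(1,3-dioxolan-2-yl)-2-methoxyphenol | COc1ccc(C2OCCO2)cc1O | intermediate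
7 | 4-fluorobenzaldehyde | O=Cc1ccc(F)cc1 | starting material
8 | 4-[5-(1,3-dioxolan-2-yl)-2-methoxyphenoxy]benzaldehyde | COc1ccc(C2OCCO2)cc1Oc1ccc(C=O)cc1 | intermediate
9 | racemic 1-(3-chloro-2-hydroxy-4,6-dimethoxyphenyl)-3-{4-[5-(1,3-dioxolan-2-yl)-2-methoxyphenoxy]phenyl}-3-hydroxypropan-1-one (aldol adduct) | COc1ccc(C2OCCO2)cc1Oc1ccc(C(O)CC(=O)c2c(O)c(Cl)c(OC)cc2OC)cc1 | intermediate (not isolated)
10 | (E)-1-(3-chloro-2-hydroxy-4,6-dimethoxyphenyl)-3-{4-[5-(1,3-dioxolan-2-yl)-2-methoxyphenoxy]phenyl}prop-2-en-1-one | COc1ccc(C2OCCO2)cc1Oc1ccc(/C=C/C(=O)c2c(O)c(Cl)c(OC)cc2OC)cc1 | intermediate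
11 | 3-{4-[(E)-3-(3-chloro-2-hydroxy-4,6-dimethoxyphenyl)-3-oxoprop-1-enyl]phenoxy}-4-methoxybenzaldehyde | COc1ccc(C=O)cc1Oc1ccc(/C=C/C(=O)c2c(O)c(Cl)c(OC)cc2OC)cc1 | intermediate
12 | paeonol (1-(2-hydroxy-4-methoxyphenyl)ethanone) | CC(=O)c1ccc(OC)cc1O | starting material
13 | racemic (E)-1-(3-chloro-2-hydroxy-4,6-dimethoxyphenyl)-3-(4-{5-[1-hydroxy-3-(2-hydroxy-4-methoxyphenyl)-3-oxopropyl]-2-methoxyphenoxy}phenyl)prop-2-en-1-one (aldol adduct) | COc1ccc(C(O)CC(=O)c2ccc(OC)cc2O)cc1Oc1ccc(/C=C/C(=O)c2c(O)c(Cl)c(OC)cc2OC)cc1 | intermediate (not isolated)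
14 | (E)-1-(3-chloro-2-hydroxy-4,6-dimethoxyphenyl)-3-(4-{5-[(E)-3-(2-hydroxy-4-methoxyphenyl)-3-oxoprop-1-enyl]-2-methoxyphenoxy}phenyl)prop-2-en-1-one (bis-chalcone) | COc1ccc(/C=C/C(=O)c2ccc(OC)cc2O)cc1Oc1ccc(/C=C/C(=O)c2c(O)c(Cl)c(OC)cc2OC)cc1 | intermediate
15 | 1-(3-chloro-2-hydroxy-4,6-dimethoxyphenyl)-2-(4-{5-[1-(2-hydroxy-4-methoxyphenyl)-3,3-dimethoxy-1-oxopropan-2-yl]-2-methoxyphenoxy}phenyl)-3,3-dimethoxypropan-1-one (diastereomer mixture) | COc1ccc(C(C(OC)OC)C(=O)c2ccc(OC)cc2O)cc1Oc1ccc(C(C(OC)OC)C(=O)c2c(O)c(Cl)c(OC)cc2OC)cc1 | intermediate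
16 | 8-chloro-5,7-dimethoxy-3-{4-[2-methoxy-5-(7-methoxy-4-oxo-4H-chromen-3-yl)phenoxy]phenyl}-4H-chromen-4-one | COc1ccc(-c2coc3cc(OC)ccc3c2=O)cc1Oc1ccc(-c2coc3c(Cl)c(OC)cc(OC)c3c2=O)cc1 | intermediate
17 | Bisoflavolin L | O=c1c(-c2ccc(O)c(Oc3ccc(-c4coc5c(Cl)c(O)cc(O)c5c4=O)cc3)c2)coc2cc(O)ccc12 | target

**Totals**
Total step count: 10. Longest linear sequence: 8 steps (1 → 2 → 4 → 10 → 11 → 14 → 15 → 16 → 17; the branch from 5 is also 8).

**Three steps most likely to fail**

Step 8 (two-fold Tl(III) rearrangement). Both aryl shifts must occur in one molecule, and the 4-aryloxyphenyl ring is only a moderate migrating group, so aurone formation or partial conversion can erode the yield. The fallback sets out from 14 and returns at 16, bypassing 15. Compound 14 is isomerised with NaOAc in refluxing EtOH (intramolecular oxa-Michael addition) to the bis-flavanone 8-chloro-5,7-dimethoxy-2-{4-[2-methoxy-5-(7-methoxy-4-oxochroman-2-yl)phenoxy]phenyl}chroman-4-one F3, a diastereomer mixture. This is then oxidised with [hydroxy(tosyloxy)iodo]benzene (2.4 equiv, MeCN, reflux), which induces the oxidative 2,3-aryl migration of flavanones and gives 16 directly, without thallium and without an acetal.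

Step 10 (four-fold demethylation). The non-chelated 7-OMe groups cleave slowly, so partially methylated mixtures are possible. The fallback sets out from 16 and returns at 17 by a staged, mechanistically different sequence. BCl3 (CH2Cl2, 0 °C) removes only the carbonyl-chelated 5-O-methyl group to give 8-chloro-5-hydroxy-7-methoxy-3-{4-[2-methoxy-5-(7-methoxy-4-oxo-4H-chromen-3-yl)phenoxy]phenyl}-4H-chromen-4-one F4. The three remaining methyl ethers are then cleaved by Brønsted-acid/chloride SN2 dealkylation in molten pyridinium chloride (190 °C) to give 17.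

Step 2 (Fries rearrangement). Para migration, ester cleavage back to 1, or an incomplete reaction next to the chlorine are the likely problems. The fallback sets out from 1 and returns at 4, with the ortho position enforced by magnesium phenoxide chelation instead of acyl migration. Compound 1 is ortho-formylated (MgCl2, Et3N, paraformaldehyde, MeCN, reflux) to 3-chloro-2-hydroxy-4,6-dimethoxybenzaldehyde F1. MeMgBr (2.5 equiv, THF, 0 °C) then gives racemic 1-(3-chloro-2-hydroxy-4,6-dimethoxyphenyl)ethanol F2, and activated MnO2 (CH2Cl2, rt) oxidises the benzylic alcohol to 4.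

**Further compounds**
F1 | step 2 | 3-chloro-2-hydroxy-4,6-dimethoxybenzaldehyde | O=Cc1c(O)c(Cl)c(OC)cc1OC
F2 | step 2 | racemic 1-(3-chloro-2-hydroxy-4,6-dimethoxyphenyl)ethanol | CC(O)c1c(O)c(Cl)c(OC)cc1OC
F3 | step 8 | 8-chloro-5,7-dimethoxy-2-{4-[2-methoxy-5-(7-methoxy-4-oxochroman-2-yl)phenoxy]phenyl}chroman-4-one (diastereomer mixture) | COc1ccc(C2CC(=O)c3ccc(OC)cc3O2)cc1Oc1ccc(C2CC(=O)c3c(OC)cc(OC)c(Cl)c3O2)cc1
F4 | step 10 | 8-chloro-5-hydroxy-7-methoxy-3-{4-[2-methoxy-5-(7-methoxy-4-oxo-4H-chromen-3-yl)phenoxy]phenyl}-4H-chromen-4-one | COc1ccc(-c2coc3cc(OC)ccc3c2=O)cc1Oc1ccc(-c2coc3c(Cl)c(OC)cc(O)c3c2=O)cc1
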